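A small charge, 0.020 M of electrophile and 0.0200 M of nucleophile, stands with free base for 8.0 d, and we want to know how much electrophile has reacted by then.

all flasks: electrophile 0.020 M
- delta: nucleophile 0.020 M; free base 0.065 M; run made earlier
- Thursday's: nucleophile 0.0200 M; free base 0.0600 M; time 8.0 d
- Monday's: nucleophile 0.0200 M; free base 0.240 M; time 8.0 d
- Friday's: nucleophile 0.0200 M; free base 0.120 M; time 8.0 d

delta run (percent of the electrophile charged)

| time / d | electrophile / % | target / % |
|---|---|---|
| 0.333 | 57.9 | 36.4 |
| 0.625 | 45.9 | 42.3 |
| 1.04 | 35.6 | 43.5 |
| 2.00 | 21.2 | 45.6 |
| 4.00 | 9.1 | 44.6 |

(standard deviation of a reading: 0.5 percentage points)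

- part of the electrophile that has reacted at the end, Thursday's
- part of the electrophile that has reacted at the end, Monday's
- part of the electrophile that has reacted at the end, Friday's
- what raising the concentration of free base from its lowest to its highest value here does to the part of the electrophile that has reacted (changes below 5 percentage points count as none) (it rises / no change / it falls)

- percent here means electrophile units held: one side product counts as two
- the numbers in the tables scatter by 0.5 percentage points (one standard deviation)
- steps thought possible: electrophile + nucleophile -> acid set free + target; nucleophile + acid set free <-> protonated nucleophile; acid set free + free base <-> salt of the base; nucleophile <-> dormant form; electrophile + target -> side product; target -> over-reaction product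
- no earlier run changes the charge of free base; that part of a forecast is a guess

In the delta run the target reads 45.6% at 2.00 d and 44.6% at 4.00 d, while the electrophile goes on falling. At the last reading 46.3% of the electrophile charged is in neither, which we take to be side product. We take the late electrophile in the delta run to fall with a fixed half-life, as it does when what it meets stays nearly constant (pseudo-first-order). So we need two times: τ, the late half-life of the electrophile, and the time still to run after the last reading.

τ = ln(2) × (4.00 d − 2.00 d) / ln(21.2% / 9.1%) = 1.64 d

time still to run = 4.00 d = 2.44 τ

electrophile left = 9.1% × exp(−ln(2) × 2.44) = 1.68%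

Thursday's has 0.0600 M of free base against the delta run's 0.065 M, so we reckon 98.3% reacted there. For more base we can only guess, but the 1.68% we reckon still unreacted is less than the 5 percentage points that counts as a change, so we expect no rise that counts.

The forecast says 97.5% for Thursday's, 99% for Friday's, 99.5% for Monday's, and no change: “Everything is near complete, so the change is under 5 points”.

Thursday's, Friday's and Monday's give 97.8%, 98.5% and 99.1%, and the trend is no change, a difference of 1.4 points.

    electrophile + nucleophile → acid set free + target (k = 0.121 /M/min)
    nucleophile + acid set free ⇌ protonated nucleophile, settled at all times (K = 1700 /M)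
    acid set free + free base ⇌ salt of the base (K = 28.3 /M, k = 0.0687 /M/min)
    nucleophile ⇌ dormant form (K = 0.430, k = 5.54 × 10⁻⁴ /min)
    electrophile + target → side product (k = 0.0180 /M/min)
    target → over-reaction product (k = 1.60 × 10⁻⁶ /min)

From 9.74% at 4.00 d in Thursday's, τ gives 1.80% at 8.00 d, and the flask holds 2.24%. From 6.10% in Monday's, τ gives 1.12%, and the flask holds 0.883%. Thursday's has not come to rest. The stretch to 80.0 d is 43.9 τ, and over it the electrophile goes from 2.24% to 0% and the side product from 55.2% to 58.0%. The target, with a half-life of 300 d by its turning into over-reaction product alone, falls from 41.8% to 34.9%, and the over-reaction product climbs from 0.783% to 7.09%.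

(The runs are simulated from invented constants, and the scatter is random.)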